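**Retrosynthetic overview**

1. The target is a flavonol. Ring C is closed last (O1–C2) by cyclodehydration of an ortho-hydroxyaryl 1,3-diketone, with loss of three MOM groups in the same operation.
2. The strategy rests on C2 of ring C: a single carbon at acyl oxidation level, flanked by C3 (the oxygen-bearing, enolisable α-carbon of a ring A ketone) and C1' of ring B (C7 of the 2,2-dimethyl-2H-chromene). It is therefore introduced as carbon monoxide, and C2–C3 and C2–C1' are both made in one palladium-catalysed carbonylative α-arylation of ketone 7 with bromide 12.
3. Ring A ketone 7: phloroglucinol, Friedel–Crafts acylation with acetoxyacetyl chloride, double C-prenylation with loss of the acetate, selective tris-MOM protection that leaves the chelated phenol free.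
4. Bromide 12: Kabbe condensation of 1-(4-bromo-2-hydroxyphenyl)ethanone with acetone (closes the pyran ring of the chromene), reduction, dehydration.
5. Order of ring formation: chromene pyran ring (step 4), then ring C (step 8); the benzene nuclei of rings A and B come from the starting materials.

Key step: step 7

Remark: diketone 14 is drawn in its open diketo form. It is expected to equilibrate with its enol and with the ring-closed 2-hydroxyflavanone hemiketal; all forms converge in step 8, so the mixture is carried forward as such.

**Route**

Step 1
Reactants: 1 phloroglucinol; 2 acetoxyacetyl chloride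
Product: 3 2-oxo-2-(2,4,6-trihydroxyphenyl)ethyl acetate
Conditions: AlCl3 (4 equiv), PhNO2/CH2Cl2, 0 °C to 40 °C; ice/dil. HCl
Reagents that add atoms: none
Why: Friedel–Crafts C-acylation of the symmetric, strongly activated phloroglucinol nucleus should stop at the mono-ketone because the first acyl group deactivates the ring, any O-acyl material being returned to carbon by Fries shift under AlCl3, while the acetoxy group keeps the future 3-oxygen masked in a form that the ortho phenol cannot displace to a benzofuranone.

Step 2
Reactants: 3 2-oxo-2-(2,4,6-trihydroxyphenyl)ethyl acetate; 4 1-bromo-3-methylbut-2-ene (prenyl bromide, 2.1 equiv)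
Product: 6 2-hydroxy-1-[2,4,6-trihydroxy-3,5-bis(3-methylbut-2-enyl)phenyl]ethanone, via free α-ketol 5 (not isolated)
Conditions: degassed 10% aq. KOH, 0 °C, 30 min; then 4 dropwise, 0 °C to rt, argon; dil. HCl
Reagents that add atoms: none
Why: Hydroxide first saponifies the activated primary acetate, and the resulting acylphloroglucinol polyanion is an ambident, enolate-like nucleophile that in water should be alkylated at its two equivalent free ring carbons by the allylic bromide (C-prenylation of acylphloroglucinols in aqueous alkali, the deoxyhumulone-type alkylation).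

Step 3
Reactants: 6 2-hydroxy-1-[2,4,6-trihydroxy-3,5-bis(3-methylbut-2-enyl)phenyl]ethanone
Product: 7 1-[2-hydroxy-4,6-bis(methoxymethoxy)-3,5-bis(3-methylbut-2-enyl)phenyl]-2-(methoxymethoxy)ethanone
Conditions: MOMCl (3.3 equiv), i-Pr2NEt (5 equiv), CH2Cl2, 0 °C to rt
Reagents that add atoms: chloromethyl methyl ether (MOMCl), COCCl
Why: Amine-mediated O-alkylation with MOMCl should acetalise the para phenol, one of the two equivalent ortho phenols and the primary alcohol, whereas the last ortho phenol is held in a strong hydrogen bond to the ketone, is flanked by a prenyl group, and in this substitution pattern resists MOMCl under amine base.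

Step 4
Reactants: 8 1-(4-bromo-2-hydroxyphenyl)ethanone; 9 acetone
Product: 10 7-bromo-2,2-dimethylchroman-4-one
Conditions: pyrrolidine (0.5 equiv), MeOH, reflux
Reagents that add atoms: none
Why: Kabbe condensation: the pyrrolidine-mediated aldol condensation of the methyl ketone with acetone gives the β,β-dimethyl enone and intramolecular oxa-Michael addition of the phenol closes the pyranone ring, which places the bromine unambiguously at C7.

Step 5
Reactants: 10 7-bromo-2,2-dimethylchroman-4-one
Product: 11 7-bromo-2,2-dimethylchroman-4-ol (racemic)
Conditions: NaBH4, MeOH, 0 °C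
Reagents that add atoms: none
Why: Borohydride reduction of the aryl ketone gives the benzylic alcohol as a racemate, which is of no consequence because this centre is destroyed in step 6, and the aryl bromide is inert to NaBH4.

Step 6
Reactants: 11 7-bromo-2,2-dimethylchroman-4-ol
Product: 12 7-bromo-2,2-dimethyl-2H-chromene
Conditions: p-TsOH·H2O (cat.), toluene, 90 °C, Dean–Stark
Reagents that add atoms: none
Why: Acid-catalysed E1 dehydration of the benzylic alcohol, driven by removal of water, gives the conjugated C3=C4 alkene of the 2H-chromene, which cannot migrate further because C2 is quaternary.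

Step 7
Reactants: 7 1-[2-hydroxy-4,6-bis(methoxymethoxy)-3,5-bis(3-methylbut-2-enyl)phenyl]-2-(methoxymethoxy)ethanone; 12 7-bromo-2,2-dimethyl-2H-chromene (1.2 equiv); 13 carbon monoxide
Product: 14 1-(2,2-dimethyl-2H-chromen-7-yl)-3-[2-hydroxy-4,6-bis(methoxymethoxy)-3,5-bis(3-methylbut-2-enyl)phenyl]-2-(methoxymethoxy)propane-1,3-dione (racemic, labile centre)
Conditions: Pd(dba)2 (5 mol%), Xantphos (5 mol%), NaN(SiMe3)2 (3.2 equiv), CO (1 atm), THF, 70 °C; aq. NH4Cl
Reagents that add atoms: none
Why: Zerovalent palladium ligated by Xantphos should add oxidatively to the C–Br bond of 12, CO insertion gives the aroyl complex of divalent palladium (C2–C1' formed), the sodium enolate at C3 of the dianion of 7 replaces bromide on palladium and C–C reductive elimination forms C2–C3, after which the 1,3-diketone is at once deprotonated by the third equivalent of base and so shielded from a second aroylation. The closest known reaction type is the palladium-catalysed carbonylative α-arylation of aryl alkyl ketones with aryl bromides to 1,3-diketones under Pd(dba)2/Xantphos. No ring is closed here; ring C stays open until step 8. The carbon between the two carbonyls (future C3) becomes a stereocentre, but it is configurationally labile, forms as a racemate and becomes sp2 in step 8, so it needs no control. The step needs C- over O-aroylation and carbonylative over direct arylation: reductive elimination from the aroyl(enolate)palladium complex favours carbon, any aryl ester formed at the ring A phenoxide is carried to the same diketone by Baker–Venkataraman acyl shift under the excess base, and the wide bite angle of Xantphos under a CO atmosphere makes insertion faster than enolate transfer to the arylpalladium species. Site selectivity is inherent because 7 has a single enolisable carbon, and the trisubstituted prenyl alkenes and the chromene alkene are poor partners for Heck-type insertion.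

Step 8
Reactants: 14 1-(2,2-dimethyl-2H-chromen-7-yl)-3-[2-hydroxy-4,6-bis(methoxymethoxy)-3,5-bis(3-methylbut-2-enyl)phenyl]-2-(methoxymethoxy)propane-1,3-dione
Product: 16 target, via MOM-protected flavone 15 (not isolated)
Conditions: conc. HCl (cat.), MeOH/THF, 45 °C; then NaHCO3
Reagents that add atoms: none
Why: Acid-catalysed cyclodehydration (the free ring A phenol adds 6-exo-trig to the C2 carbonyl and the hemiketal loses water to give the aromatic γ-pyrone of ring C) should precede or accompany methanolysis of the three MOM acetals, and dilute acid at moderate temperature is chosen because ortho-prenyl phenols and the chromene alkene (here deactivated by the flavone carbon para to its styrenic position) are expected to survive it; the target has no stereocentre.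

**Compound list**

1 | phloroglucinol (benzene-1,3,5-triol) | Oc1cc(O)cc(O)c1 | starting material
2 | acetoxyacetyl chloride | CC(=O)OCC(=O)Cl | starting material
3 | 2-oxo-2-(2,4,6-trihydroxyphenyl)ethyl acetate | CC(=O)OCC(=O)c1c(O)cc(O)cc1O | intermediate
4 | 1-bromo-3-methylbut-2-ene (prenyl bromide) | CC(C)=CCBr | starting material
5 | 2-hydroxy-1-(2,4,6-trihydroxyphenyl)ethanone (free α-ketol, not isolated) | OCC(=O)c1c(O)cc(O)cc1O | intermediate
6 | 2-hydroxy-1-[2,4,6-trihydroxy-3,5-bis(3-methylbut-2-enyl)phenyl]ethanone | OCC(=O)c1c(O)c(CC=C(C)C)c(O)c(CC=C(C)C)c1O | intermediate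
7 | 1-[2-hydroxy-4,6-bis(methoxymethoxy)-3,5-bis(3-methylbut-2-enyl)phenyl]-2-(methoxymethoxy)ethanone | COCOCC(=O)c1c(O)c(CC=C(C)C)c(OCOC)c(CC=C(C)C)c1OCOC | intermediate
8 | 1-(4-bromo-2-hydroxyphenyl)ethanone | CC(=O)c1ccc(Br)cc1O | starting material
9 | acetone | CC(C)=O | starting material
10 | 7-bromo-2,2-dimethylchroman-4-one | CC1(C)CC(=O)c2ccc(Br)cc2O1 | intermediate
11 | 7-bromo-2,2-dimethylchroman-4-ol (racemic) | CC1(C)CC(O)c2ccc(Br)cc2O1 | intermediate
12 | 7-bromo-2,2-dimethyl-2H-chromene | Brc1ccc2c(c1)OC(C)(C)C=C2 | intermediate
13 | carbon monoxide | [C-]#[O+] | starting material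
14 | 1-(2,2-dimethyl-2H-chromen-7-yl)-3-[2-hydroxy-4,6-bis(methoxymethoxy)-3,5-bis(3-methylbut-2-enyl)phenyl]-2-(methoxymethoxy)propane-1,3-dione (racemic, labile centre) | COCOC(C(=O)c1ccc2c(c1)OC(C)(C)C=C2)C(=O)c1c(O)c(CC=C(C)C)c(OCOC)c(CC=C(C)C)c1OCOC | intermediate
15 | 2-(2,2-dimethyl-2H-chromen-7-yl)-3,5,7-tris(methoxymethoxy)-6,8-bis(3-methylbut-2-enyl)-4H-chromen-4-one (not isolated) | COCOc1c(-c2ccc3c(c2)OC(C)(C)C=C3)oc2c(CC=C(C)C)c(OCOC)c(CC=C(C)C)c(OCOC)c2c1=O | intermediate
16 | 2-(2,2-dimethyl-2H-chromen-7-yl)-3,5,7-trihydroxy-6,8-bis(3-methylbut-2-enyl)-4H-chromen-4-one | CC(C)=CCc1c(O)c(CC=C(C)C)c2oc(-c3ccc4c(c3)OC(C)(C)C=C4)c(O)c(=O)c2c1O | target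

**Step count**

Total: 8 steps. Longest linear sequence: 5 steps (1, 2, 3, 7, 8; the branch 4, 5, 6, 7, 8 is equally long).

**Steps most likely to fail, with fallbacks**

1. Step 7. The hindered dianion of 7 may transfer too slowly to the aroylpalladium complex, so that CO-free direct arylation, capture of the aroyl complex by the silylamide, or catalyst deactivation under CO takes over. The fallback replaces the three-component coupling by a two-component Claisen-type aroylation. It sets out from 12 and 7 and comes back at 14. Bromine–lithium exchange on 12 (n-BuLi, THF, −78 °C) and quenching with CO2 should give 2,2-dimethyl-2H-chromene-7-carboxylic acid F1. Carbonyldiimidazole in THF converts it into the acyl imidazolide (2,2-dimethyl-2H-chromen-7-yl)(1H-imidazol-1-yl)methanone F2, which avoids exposing the chromene to HCl. The dianion of 7 (LiN(SiMe3)2, 3 equiv, THF, −78 °C to 0 °C) is then aroylated at C3 by F2; any ester formed at the phenoxide converges by Baker–Venkataraman shift, giving 14.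

2. Step 2. Alkylation of the polyanion may not stop cleanly at the 3,5-di-C-prenyl stage (mono-prenylation, geminal diprenylation with loss of aromaticity, O-prenylation), and the α-ketol may be oxidised in alkali if air is admitted. The fallback builds the two side chains by sigmatropic shift and olefin metathesis. It sets out from 3 and comes back at 6. Allyl bromide and K2CO3 in acetone should give 2-[2,4-bis(prop-2-enyloxy)-6-hydroxyphenyl]-2-oxoethyl acetate F3, the chelated phenol staying free. Double aromatic Claisen rearrangement (N,N-diethylaniline, 190 °C; ortho shift, or para shift through Cope relay where the ortho carbon is already taken) converges on 2-oxo-2-[2,4,6-trihydroxy-3,5-di(prop-2-enyl)phenyl]ethyl acetate F4. Cross-metathesis with excess 2-methylbut-2-ene and second-generation Grubbs catalyst (CH2Cl2, 40 °C) gives 2-oxo-2-[2,4,6-trihydroxy-3,5-bis(3-methylbut-2-enyl)phenyl]ethyl acetate F5. Methanolysis of the acetate (K2CO3, MeOH, 0 °C, argon) gives 6.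

3. Step 8. Under protic acid the freed 5- and 7-hydroxyls may add to the neighbouring prenyl alkenes (chroman formation), or methanol may add to the chromene alkene, before MOM cleavage is complete. The fallback separates ring closure from deprotection and changes the deprotection from Brønsted-acid solvolysis to thiol transacetalisation. It sets out from 14 and comes back at 16, and makes no compound outside the compound list (F0). Buffered cyclodehydration (NaOAc, AcOH, 80 °C) should give the MOM-protected flavone 15, now isolated; partial MOM loss at this stage is harmless. The acetals are then removed with ZnBr2 and n-PrSH in CH2Cl2 at 0 °C within minutes to give 16.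

**Further compounds**

F1 | step 7 | 2,2-dimethyl-2H-chromene-7-carboxylic acid | OC(=O)c1ccc2c(c1)OC(C)(C)C=C2
F2 | step 7 | (2,2-dimethyl-2H-chromen-7-yl)(1H-imidazol-1-yl)methanone | O=C(c1ccc2c(c1)OC(C)(C)C=C2)n1ccnc1
F3 | step 2 | 2-[2,4-bis(prop-2-enyloxy)-6-hydroxyphenyl]-2-oxoethyl acetate | CC(=O)OCC(=O)c1c(O)cc(OCC=C)cc1OCC=C
F4 | step 2 | 2-oxo-2-[2,4,6-trihydroxy-3,5-di(prop-2-enyl)phenyl]ethyl acetate | CC(=O)OCC(=O)c1c(O)c(CC=C)c(O)c(CC=C)c1O
F5 | step 2 | 2-oxo-2-[2,4,6-trihydroxy-3,5-bis(3-methylbut-2-enyl)phenyl]ethyl acetate | CC(=O)OCC(=O)c1c(O)c(CC=C(C)C)c(O)c(CC=C(C)C)c1O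
F0 | step 8 | none | none
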